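## The problem

Eremophilane numbering is used throughout: ring A is C1–C5 with C10, ring B is C5–C10, C14 and C15 are the methyl groups on C5 and C4, and C11 is the exocyclic carbon on C7 carrying C12 (CH2OH) and C13 (CH3); β is the face that carries C14, α the other. Target 21 is the 3α-(2E,4E,6E)-5-methyldodeca-2,4,6-trienoate of a 9α,12-dihydroxyeremophil-7(11)-en-8-one, (3R,4R,5R,9S,10R), a trans-fused decalin whose quaternary C5 is wedged between the methyl-bearing C4 and the ring-fusion carbon C10. Only C5 is fixed for good. In the chair–chair trans-decalin the C4 methyl, the C9 hydroxyl and the C3 oxygen are all equatorial, so C5 can steer C10, C4 and C9 by equilibration once a carbonyl stands next to each (C9 for C10, C3 for C4, C8 for C9). C3 is the exception: the axial trajectory to a C3 ketone is shielded by the syn-axial C14, so hydride gives the axial carbinol and the equatorial ester must come by inversion. The tetrasubstituted C7=C11 alkene must be formed with C12 cis to C6, although the two C11 substituents differ little in size. The α-ketol (C8/C9) is prone to epimerisation, ketol shift and autoxidation in base; the alkylidene ketone to γ-deprotonation and, as its Z isomer with a free C12 hydroxyl, to furan formation in acid; the trienoate to hydrides, nucleophiles and light. The ester therefore arrives late and the last deprotection is buffered. The enabling feature is that ring B with its C5 methyl and C8/C9 oxygens is a reduced 2-methoxy-5-methyl-1,4-benzoquinone (3), and C1–C4 with the C3 oxygen and C15 is the silyl dienol ether 2 of pent-1-en-3-one (1); a Diels–Alder reaction forms C4–C5 and C1–C10 and closes ring A.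

## Retrosynthesis

Target 21 is the desilylated form of bis-silyl ether 20. The C7=C11 π bond of 20 is traced to tertiary aldol 19 (C11–OH, C7–H). Cutting here, and not by olefination of a C7 carbonyl, keeps C8 as the only ring B carbonyl and uses its α-acidity for the elimination. The forward step must give the 7(11)E isomer from a mixture of aldol diastereomers.

The C3–O ester bond of 19 is cut with inversion, giving acid 18 and the axial 3β-alcohol 11. A cut with retention would need the equatorial 3α-alcohol, which hydride does not deliver past the syn-axial C14. Joining the acid this late spares the triene all reductions. The forward Mitsunobu step must substitute at a hindered axial carbinol without elimination.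

In 11 the C7–C11, C6–H and C3–H bonds are cut together, giving enone-ketone 9 and the commercial ketone 10 (C11–C13 with the C12 oxygen). Compared with deprotonating a saturated C8 ketone, where C7 and C9 compete, conjugate hydride addition to the 6-en-8-one of 9 places the enolate at C7 without choice. The same hydride sets C3. The precursor has lost three carbons and three stereocentres.

Enone-ketone 9 goes back by equilibration of C4 and C9 to silyl ether 8, by silylation to ketol 7, and by acid-induced 1,3-carbonyl transposition to diol 6. Diol 6 comes from ene-dione 5 by hydride reduction. These steps change no skeletal bond; they convert the quinone oxidation pattern (C6, C9 carbonyls, C8 methoxy) into the target pattern (C8 ketone, C9 carbinol, C6 on its way to CH2). They are ordered so that C4 is equilibrated only when C6 no longer carries a peri oxygen.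

Trans-fused 5 comes from cis-fused adduct 4 by epimerisation at C10, the only centre acidified by the C9 ketone.

The key cut is C4–C5 and C1–C10 of 4, giving diene 2 and quinone 3. An annulation that forms C5–C10 and C3–C4 from a cyclohexanone would bring neither the C8/C9 oxygens nor a catalytic entry to the quaternary centre. Here both commercial partners carry all three ring oxygens and both methyl groups. The forward reaction must choose the methyl-bearing alkene of 3, join the two methyl-bearing carbons, and select endo and one quinone face.

Diene 2 is the Z silyl dienol ether of 1 (O–Si bond).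

Acid 18 is cut at C2=C3 (Wittig on dienal 16, made in the flask from dienol 15) and at C6=C7 (vinylogous Horner–Wadsworth–Emmons of hexanal 12 with phosphonate 13, via dienoate 14 and ester 17). Both olefinations use aldehydes, which give better E control than a ketone olefination at the methyl-bearing C5.

## Roads not taken

Alternative 1: The cut is C5–C10 of ring A, with the C3–O bond sacrificed. Forward, the C9 carboxyl is held as a lactone on the C3 oxygen. Its silyl ketene acetal (LDA, Me3SiCl, heat) rearranges [3,3] onto the C4=C5 alkene and gives cyclohexene acid A1. The merit is that C5 and C10 are set together, stereospecifically and in the trans sense, from alkene geometry and one carbinol centre. Hydroboration of the resulting C3=C4 alkene from the α-face would then give the 3α-oxygen and 4β-methyl in one syn addition. On these points this road is better than the chosen one, which needs an equilibration at C10, another at C4 and an inversion at C3. Its weak points are that an enantiopure lactone with a geometrically pure tetrasubstituted alkene must be made first, that the lactone forces a boat transition state, and that ring B, both its oxygens and the alkylidene are still missing after the key step. The chosen plan sets against it a bicyclic skeleton with all ring oxygens in two steps from commercial compounds, with chirality from a catalyst.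

Alternative 2: The cut is C9–C10 and C4–C5, so both rings form in one cationic cascade. Forward, Cu(OTf)2 with the tert-butyl bis(oxazoline) chelates the C9 aldehyde and C8 ketone; the aldehyde adds to the (E)-C5=C10 alkene and the C5 cation is captured by C4 of the (Z)-silyl enol ether, giving dione A2. The merit is the shortest conceivable entry: four stereocentres, trans fusion, equatorial C4 methyl and C9 hydroxyl in one step, with no epimerisation. In step count to the core it beats the chosen plan. Its weak points are mechanistic. The silyl enol ether is a far better nucleophile than the trisubstituted alkene, so intermolecular aldol addition to the activated aldehyde and simple ene termination compete. An enantioselective cascade of this kind has not been shown. A2 also carries two saturated ketones (C3, C8) that must be told apart, and its C7 must be enolised against C9. The chosen plan rests on a known reaction class, keeps C3 masked as an enol ether apart from the C8/C9 oxygens, and lets an enone dictate the C7 enolate.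

Alternative 3: The cut is C7–C8 and C11–C13. Forward, Ni(cod)2 couples the C8 aldehyde with the C7≡C11 alkyne while Me2Zn transfers methyl to C11, closing ring B as allylic alcohol A3. The merit is that the alkene geometry follows from syn addition across the alkyne, which is exactly where the chosen plan is weakest. Here this road is better. Its weak points are that the key step solves none of the decalin stereochemistry: C3, C4, C5, C9 and C10 must all be in place on a monocyclic precursor with the alkynyl chain on quaternary C5, which means a long linear sequence. Hydride transfer may compete with methyl transfer, and C8 must still be oxidised. The chosen plan reaches the core in two steps and sets against the geometry problem the steric bias of the elimination in step 14, with an aldehyde-level fallback.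

Key step: step 2

Assumption: (S)-1,1'-bi-2-naphthol is written in step 2; which antipode leads to the 5R series must be fixed by correlation of adduct 4, and the mirror-image ligand is used if the sense is opposite.

## Steps

Step 1
Reactants: 1 pent-1-en-3-one
Product: 2 (3Z)-3-(triisopropylsilyloxy)penta-1,3-diene
Conditions: i-Pr3SiOTf, Et3N, CH2Cl2, 0 °C to rt
Reagents that add atoms: triisopropylsilyl trifluoromethanesulfonate, CC(C)[Si](OS(=O)(=O)C(F)(F)F)(C(C)C)C(C)C
Why: Silyl triflate and amine convert the ethyl ketone into its silyl enol ether (soft enolisation); the Z enol ether, with the methyl group cis to oxygen and away from the vinyl group, is the expected isomer and is the one whose methyl group points outward in the s-cis diene.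

Step 2
Reactants: 2 (3Z)-3-(triisopropylsilyloxy)penta-1,3-diene, 3 2-methoxy-5-methyl-1,4-benzoquinone
Product: 4 cis-fused adduct (4S,5R,10S): ring A 2-ene with 3-triisopropylsilyloxy and 4α-methyl, 5β-methyl, 10β-H, ring B 8-methoxy-7-ene-6,9-dione
Conditions: TiCl2(OiPr)2 (20 mol %), (S)-BINOL (20 mol %), 4 Å MS, CH2Cl2–toluene, −78 to −30 °C
Reagents that add atoms: none
Why: The titanium–binaphthol complex should bind the quinone as a five-membered chelate through the C9 carbonyl and the C8 methoxy oxygen, which activates the C5=C10 alkene and makes C5, the β-carbon of the bound carbonyl, its electrophilic end; the closest known reaction type is the titanium–binaphthol-catalysed Diels–Alder reaction of quinones. The cycloaddition is a concerted, asynchronous endo [4+2] in which the C4–C5 bond is the more advanced. Ring A closes as a six-membered ring by suprafacial addition of both diene termini to one face of the C5=C10 alkene, so the C5 methyl and the C10 hydrogen are cis. C5, and with it the absolute configuration of the series, is set by the quinone face left open by the binaphthol ligand. C10 follows from C5 through the suprafacial addition, and C4 from the endo transition state together with the Z enol ether geometry, which places the C4 methyl trans to the C5 methyl. Site selectivity rests on the methoxy group, which deactivates its own alkene. Regioselectivity rests on the siloxy group, which makes the methyl-bearing diene terminus the nucleophilic one against the weaker opposing effect of that methyl group, and on the chelate, which singles out the C9 carbonyl over the vinylogous-ester C6 carbonyl. The bulky triisopropylsilyl group protects the enol ether from cleavage or silyl transfer by the Lewis acid.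

Step 3
Reactants: 4 cis-fused adduct
Product: 5 trans-fused adduct (4S,5R,10R): as 4 but 10α-H
Conditions: DBU (0.2 equiv), CH2Cl2, rt
Reagents that add atoms: none
Why: Reversible deprotonation at C10, the only carbon acidified by the C9 ketone of the ene-dione, equilibrates the ring fusion (base epimerisation). The trans isomer should prevail because it frees the 4α-methyl group from the concave face under ring B; C5, C4 and the silyl enol ether are not touched.

Step 4
Reactants: 5 trans-fused adduct
Product: 6 trans-fused 6,9-diol: ring A as in 5, ring B 8-methoxy-7-ene-6,9-diol (carbinol epimers at C6 and C9)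
Conditions: LiAlH4, THF, −78 to 0 °C; then H2O
Reagents that add atoms: none
Why: Hydride reduces the C9 ketone and, in 1,2-fashion, the vinylogous-ester C6 carbonyl, while both enol ethers are inert (LiAlH4 reduction). The C6 carbinol centre is lost in step 5 and the C9 centre is corrected in step 7, so the epimer mixture is carried on.

Step 5
Reactants: 6 trans-fused 6,9-diol
Product: 7 trans-fused 9-hydroxy-4α,5β-dimethyl-10α-H-decal-6-ene-3,8-dione (C9 epimers)
Conditions: 2 M aq. HCl, THF, 0 °C to rt
Reagents that add atoms: water, O
Why: Aqueous acid hydrolyses the methyl enol ether to the C8 ketone and expels the C6 hydroxyl as water (1,3-carbonyl transposition of a reduced vinylogous ester), leaving the C6=C7 enone with the C9 hydroxyl in place. The silyl enol ether is hydrolysed in the same pot by protonation at C2, so C4 keeps its configuration.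

Step 6
Reactants: 7 ketol-dione
Product: 8 9-(tert-butyldimethylsilyloxy)-4α,5β-dimethyl-10α-H-decal-6-ene-3,8-dione (C9 epimers)
Conditions: t-BuMe2SiOTf, 2,6-lutidine, CH2Cl2, −78 °C
Reagents that add atoms: tert-butyldimethylsilyl trifluoromethanesulfonate, CC(C)(C)[Si](C)(C)OS(=O)(=O)C(F)(F)F
Why: Silyl triflate with a hindered pyridine base silylates the α-ketol hydroxyl without enolising either ketone at low temperature (silyl ether formation). Capping the hydroxyl closes the enediol pathway by which base could shift the ketol and expose C10.

Step 7
Reactants: 8 silyl ether (C9 epimers, 4α-methyl)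
Product: 9 9α-(tert-butyldimethylsilyloxy)-4β,5β-dimethyl-10α-H-decal-6-ene-3,8-dione
Conditions: DBU, toluene, 60 °C, argon
Reagents that add atoms: none
Why: DBU equilibrates the two centres that flank ketones (base epimerisation): C4 through the C3 enolate, where axial protonation anti to C14 and the equatorial preference of the methyl group point the same way, and C9 through the α'-enolate of the enone, where the silyloxy group escapes the 1,3-diaxial contact with C14. C10 is not acidic and the enone has no γ-hydrogen because C5 is quaternary. The C4 preference amounts to about one gauche interaction, so residual 4α epimer is separated and resubmitted.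

Step 8
Reactants: 9 enone-ketone, 10 1-(tert-butyldimethylsilyloxy)propan-2-one
Product: 11 9α,12-bis(tert-butyldimethylsilyloxy)-3β,11-dihydroxy-4β,5β-dimethyl-10α-H-eremophilan-8-one (mixture at C7 and C11)
Conditions: LiBH(s-Bu)3 (L-Selectride, 2.2 equiv), THF, −78 °C; then 10, −78 °C; AcOH, −78 °C
Reagents that add atoms: none
Why: The trialkylborohydride adds hydride to C6 of the enone and so generates the C7–C8 enolate without a regiochemical choice; the enolate is trapped by the α-silyloxy ketone 10 (reductive aldol). The second equivalent reduces the C3 ketone from the open α-face, the β-face being blocked by the syn-axial C14, and gives the axial 3β-alcohol. The centres at C7 and C11 are removed in step 14.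

Step 9
Reactants: 12 hexanal, 13 triethyl (2E)-3-methyl-4-phosphonobut-2-enoate
Product: 14 ethyl (2E,4E)-3-methyldeca-2,4-dienoate
Conditions: LiN(SiMe3)2, THF–DMPU, −78 to 0 °C
Reagents that add atoms: none
Why: The lithiated phosphonate adds to hexanal through its α-carbon and loses phosphate (vinylogous Horner–Wadsworth–Emmons olefination), giving the new disubstituted alkene E and the 2E trisubstituted alkene as the major isomer; minor 2Z isomer is removed by chromatography.

Step 10
Reactants: 14 ethyl (2E,4E)-3-methyldeca-2,4-dienoate
Product: 15 (2E,4E)-3-methyldeca-2,4-dien-1-ol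
Conditions: i-Bu2AlH, CH2Cl2, −78 °C; aqueous work-up
Reagents that add atoms: none
Why: Two equivalents of the aluminium hydride reduce the conjugated ester to the allylic alcohol without touching the diene (ester reduction).

Step 11
Reactants: 15 (2E,4E)-3-methyldeca-2,4-dien-1-ol
Product: 17 ethyl (2E,4E,6E)-5-methyldodeca-2,4,6-trienoate, via (2E,4E)-3-methyldeca-2,4-dienal 16 (not isolated)
Conditions: MnO2, Ph3P=CHCO2Et, CH2Cl2, rt
Reagents that add atoms: ethyl (triphenylphosphoranylidene)acetate, CCOC(=O)C=P(c1ccccc1)(c1ccccc1)c1ccccc1
Why: MnO2 oxidises the allylic alcohol to dienal 16, which is intercepted in the same flask by the stabilised ylide (allylic oxidation followed by Wittig olefination), so the sensitive aldehyde is not handled. The stabilised ylide gives the E alkene.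

Step 12
Reactants: 17 ethyl (2E,4E,6E)-5-methyldodeca-2,4,6-trienoate
Product: 18 (2E,4E,6E)-5-methyldodeca-2,4,6-trienoic acid
Conditions: LiOH, THF–MeOH–H2O, rt; then aq. HCl to pH 3
Reagents that add atoms: lithium hydroxide, [Li+].[OH-]
Why: Saponification of the ethyl ester frees the acid; the mild conditions should leave the triene geometry intact.

Step 13
Reactants: 11 3β-alcohol, 18 (2E,4E,6E)-5-methyldodeca-2,4,6-trienoic acid
Product: 19 9α,12-bis(tert-butyldimethylsilyloxy)-11-hydroxy-8-oxo-4β,5β-dimethyl-10α-H-eremophilan-3α-yl (2E,4E,6E)-5-methyldodeca-2,4,6-trienoate (mixture at C7 and C11)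
Conditions: PPh3, DIAD, toluene, 0 °C to rt
Reagents that add atoms: none
Why: Mitsunobu esterification activates the axial 3β-hydroxyl as an oxyphosphonium ion, which the carboxylate of 18 displaces from the α-face (SN2), so the ester arrives equatorial (3α, 3R). The backside trajectory is flanked only by the axial hydrogens on C2 and C4, and the tertiary C11 hydroxyl does not react.

Step 14
Reactants: 19 aldol ester
Product: 20 9α,12-bis(tert-butyldimethylsilyloxy)-8-oxo-4β,5β-dimethyl-10α-H-eremophil-7(11)E-en-3α-yl (2E,4E,6E)-5-methyldodeca-2,4,6-trienoate
Conditions: Ph2S[OC(CF3)2Ph]2, CH2Cl2, 0 °C to rt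
Reagents that add atoms: none
Why: The sulfurane turns the tertiary hydroxyl into a leaving group that is lost together with the acidic C7 hydrogen (E1cB-like dehydration of a β-hydroxy ketone), giving the conjugated alkylidene ketone. The 7(11)E isomer should be favoured because the larger CH2OSi residue takes the side of the C6 methylene and the methyl group the side of the C8 oxygen, the same preference that places the β-substituent of an enone trans to the carbonyl group; any Z isomer is removed by chromatography.

Step 15
Reactants: 20 bis-silyl ether
Product: 21 (3R,4R,5R,9S,10R)-9,12-dihydroxy-8-oxoeremophil-7(11)E-en-3-yl (2E,4E,6E)-5-methyldodeca-2,4,6-trienoate (CNP0226738.2)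
Conditions: HF·pyridine, pyridine, THF, 0 °C to rt
Reagents that add atoms: none
Why: Buffered fluoride cleaves both silyl ethers (desilylation) without the base or strong acid that would endanger the α-ketol, the alkene geometry or the trienoate.

## Compound list

1 | pent-1-en-3-one | CCC(=O)C=C | starting material
2 | (3Z)-3-(triisopropylsilyloxy)penta-1,3-diene | C=C/C(O[Si](C(C)C)(C(C)C)C(C)C)=C/C | intermediate
3 | 2-methoxy-5-methyl-1,4-benzoquinone | COC1=CC(=O)C(C)=CC1=O | starting material
4 | cis-fused adduct (4S,5R,10S): 3-triisopropylsilyloxy-2-ene, 4α-methyl, 5β-methyl, 10β-H, 8-methoxy-7-ene-6,9-dione | CC(C)[Si](C(C)C)(C(C)C)OC1=CC[C@@H]2C(=O)C(OC)=CC(=O)[C@]2(C)[C@@H]1C | intermediate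
5 | trans-fused adduct (4S,5R,10R): as 4 but 10α-H | CC(C)[Si](C(C)C)(C(C)C)OC1=CC[C@H]2C(=O)C(OC)=CC(=O)[C@]2(C)[C@@H]1C | intermediate
6 | trans-fused 8-methoxy-7-ene-6,9-diol with ring A as in 5 (epimers at C6 and C9) | CC(C)[Si](C(C)C)(C(C)C)OC1=CC[C@H]2C(O)C(OC)=CC(O)[C@]2(C)[C@@H]1C | intermediate
7 | 9-hydroxy-4α,5β-dimethyl-10α-H-decal-6-ene-3,8-dione (C9 epimers) | O=C1CC[C@H]2C(O)C(=O)C=C[C@]2(C)[C@@H]1C | intermediate
8 | 9-(tert-butyldimethylsilyloxy)-4α,5β-dimethyl-10α-H-decal-6-ene-3,8-dione (C9 epimers) | O=C1CC[C@H]2C(O[Si](C)(C)C(C)(C)C)C(=O)C=C[C@]2(C)[C@@H]1C | intermediate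
9 | 9α-(tert-butyldimethylsilyloxy)-4β,5β-dimethyl-10α-H-decal-6-ene-3,8-dione | O=C1CC[C@H]2[C@H](O[Si](C)(C)C(C)(C)C)C(=O)C=C[C@]2(C)[C@H]1C | intermediate
10 | 1-(tert-butyldimethylsilyloxy)propan-2-one | CC(=O)CO[Si](C)(C)C(C)(C)C | starting material
11 | 9α,12-bis(tert-butyldimethylsilyloxy)-3β,11-dihydroxy-4β,5β-dimethyl-10α-H-eremophilan-8-one (mixture at C7, C11) | O[C@H]1CC[C@H]2[C@H](O[Si](C)(C)C(C)(C)C)C(=O)C(C(C)(O)CO[Si](C)(C)C(C)(C)C)C[C@]2(C)[C@H]1C | intermediate
12 | hexanal | CCCCCC=O | starting material
13 | triethyl (2E)-3-methyl-4-phosphonobut-2-enoate | CCOC(=O)/C=C(\C)CP(=O)(OCC)OCC | starting material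
14 | ethyl (2E,4E)-3-methyldeca-2,4-dienoate | CCCCC/C=C/C(C)=C/C(=O)OCC | intermediate
15 | (2E,4E)-3-methyldeca-2,4-dien-1-ol | CCCCC/C=C/C(C)=C/CO | intermediate
16 | (2E,4E)-3-methyldeca-2,4-dienal | CCCCC/C=C/C(C)=C/C=O | intermediate (not isolated)
17 | ethyl (2E,4E,6E)-5-methyldodeca-2,4,6-trienoate | CCCCC/C=C/C(C)=C/C=C/C(=O)OCC | intermediate
18 | (2E,4E,6E)-5-methyldodeca-2,4,6-trienoic acid | CCCCC/C=C/C(C)=C/C=C/C(=O)O | intermediate
19 | 9α,12-bis(tert-butyldimethylsilyloxy)-11-hydroxy-8-oxo-4β,5β-dimethyl-10α-H-eremophilan-3α-yl (2E,4E,6E)-5-methyldodeca-2,4,6-trienoate (mixture at C7, C11) | CCCCC/C=C/C(C)=C/C=C/C(=O)O[C@@H]1CC[C@H]2[C@H](O[Si](C)(C)C(C)(C)C)C(=O)C(C(C)(O)CO[Si](C)(C)C(C)(C)C)C[C@]2(C)[C@H]1C | intermediate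
20 | 9α,12-bis(tert-butyldimethylsilyloxy)-8-oxo-4β,5β-dimethyl-10α-H-eremophil-7(11)E-en-3α-yl (2E,4E,6E)-5-methyldodeca-2,4,6-trienoate | CCCCC/C=C/C(C)=C/C=C/C(=O)O[C@@H]1CC[C@H]2[C@H](O[Si](C)(C)C(C)(C)C)C(=O)/C(=C(\C)CO[Si](C)(C)C(C)(C)C)C[C@]2(C)[C@H]1C | intermediate
21 | (3R,4R,5R,9S,10R)-9,12-dihydroxy-8-oxoeremophil-7(11)E-en-3-yl (2E,4E,6E)-5-methyldodeca-2,4,6-trienoate | CCCCC/C=C/C(C)=C/C=C/C(=O)O[C@@H]1CC[C@H]2[C@H](O)C(=O)/C(=C(\C)CO)C[C@]2(C)[C@H]1C | target

## Step count and least certain steps

Total: 15 steps. Longest linear sequence: 11 steps (steps 1–8 and 13–15, from pent-1-en-3-one); acid 18 is made in 4 steps (9–12) and joined in step 13.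

Step 2 (key step). The likely failures are poor facial discrimination if the quinone binds the titanium centre through one carbonyl only and not as the chelate, which would also erode regiocontrol; a stepwise conjugate addition with silyl transfer in place of cycloaddition; and slow reaction because two methyl-bearing carbons must be joined. The fallback separates bond formation from enantiocontrol. Diene 2 and quinone 3 are combined thermally or with BF3·OEt2 to give the racemic cis adduct F1, which is resolved by preparative chromatography on a chiral stationary phase. The route is rejoined at 4.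

Step 14. The likely failure is poor control of alkene geometry. An anti elimination is stereospecific and 19 is a diastereomer mixture, while the steric difference between CH3 and CH2OSi that should favour E is small; loss of a C13 proton toward an isopropenyl isomer is a second risk. The fallback builds the side chain at the aldehyde level, where the two carbonyl groups on the alkene should settle trans to each other under equilibration, as in other ene-dicarbonyl compounds.
- From 9, LiBH(s-Bu)3 followed by 1,1-dimethoxypropan-2-one gives the acetal aldol F2 (3β-hydroxyl formed as in step 8).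
- Aqueous acid (TsOH, acetone–water) unmasks the aldehyde, dehydrates the aldol and equilibrates the product to the 7(11)E keto-enal F3.
- NaBH(OAc)3 reduces the aldehyde selectively to the allylic alcohol F4.
- t-BuMe2SiCl with imidazole silylates the primary hydroxyl only, giving the 3β-hydroxy alkylidene ketone F5.
- Mitsunobu esterification of F5 with 18 rejoins the route at 20.

Step 13. The likely failures are sluggish activation of an axial hydroxyl that is syn-axial to C14 and next to the C4 methyl, and elimination through the anti-periplanar axial hydrogens on C2 and C4. The fallback separates activation from substitution. Alcohol 11 is converted with methanesulfonyl chloride in pyridine into the 3β-mesylate F6 (the tertiary hydroxyl is left), and the small leaving group is displaced with inversion by the caesium salt of 18 (Cs2CO3, DMF). The route is rejoined at 19.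

Step 8. The likely failures are competing 1,2-reduction of the enone, reversal of the aldol addition to a ketone acceptor on warming, and proton transfer that moves the enolate to C9. The fallback separates enolate formation from C–C bond formation. After reduction of 9 with LiBH(s-Bu)3 the enolate and the C3 alkoxide are trapped with Me3SiCl to give the bis(trimethylsilyl) compound F7. Its silyl enol ether is combined with 10 in a Lewis-acid aldol addition (TiCl4, CH2Cl2, −78 °C), and aqueous work-up frees the C3 hydroxyl. The route is rejoined at 11.

## Further compounds

F1 | step 2 | racemic cis adduct (4 together with its mirror image) | CC(C)[Si](C(C)C)(C(C)C)OC1=CC[C@@H]2C(=O)C(OC)=CC(=O)[C@]2(C)[C@@H]1C.CC(C)[Si](C(C)C)(C(C)C)OC1=CC[C@H]2C(=O)C(OC)=CC(=O)[C@@]2(C)[C@H]1C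
F2 | step 14 | 9α-(tert-butyldimethylsilyloxy)-3β,11-dihydroxy-12,12-dimethoxy-4β,5β-dimethyl-10α-H-eremophilan-8-one (mixture at C7, C11) | O[C@H]1CC[C@H]2[C@H](O[Si](C)(C)C(C)(C)C)C(=O)C(C(C)(O)C(OC)OC)C[C@]2(C)[C@H]1C
F3 | step 14 | 9α-(tert-butyldimethylsilyloxy)-3β-hydroxy-8-oxo-4β,5β-dimethyl-10α-H-eremophil-7(11)E-en-12-al | O[C@H]1CC[C@H]2[C@H](O[Si](C)(C)C(C)(C)C)C(=O)/C(=C(\C)C=O)C[C@]2(C)[C@H]1C
F4 | step 14 | 9α-(tert-butyldimethylsilyloxy)-3β,12-dihydroxy-4β,5β-dimethyl-10α-H-eremophil-7(11)E-en-8-one | O[C@H]1CC[C@H]2[C@H](O[Si](C)(C)C(C)(C)C)C(=O)/C(=C(\C)CO)C[C@]2(C)[C@H]1C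
F5 | step 14 | 9α,12-bis(tert-butyldimethylsilyloxy)-3β-hydroxy-4β,5β-dimethyl-10α-H-eremophil-7(11)E-en-8-one | O[C@H]1CC[C@H]2[C@H](O[Si](C)(C)C(C)(C)C)C(=O)/C(=C(\C)CO[Si](C)(C)C(C)(C)C)C[C@]2(C)[C@H]1C
F6 | step 13 | 3β-methanesulfonate of 11 | CS(=O)(=O)O[C@H]1CC[C@H]2[C@H](O[Si](C)(C)C(C)(C)C)C(=O)C(C(C)(O)CO[Si](C)(C)C(C)(C)C)C[C@]2(C)[C@H]1C
F7 | step 8 | 9α-(tert-butyldimethylsilyloxy)-3β,8-bis(trimethylsilyloxy)-4β,5β-dimethyl-10α-H-decal-7-ene | C[Si](C)(C)O[C@H]1CC[C@H]2[C@H](O[Si](C)(C)C(C)(C)C)C(O[Si](C)(C)C)=CC[C@]2(C)[C@H]1C
A1 | alternative 1 | (1R,2S)-2-[3-(benzyloxy)propyl]-2,3-dimethylcyclohex-3-ene-1-carboxylic acid | OC(=O)[C@@H]1CCC=C(C)[C@@]1(C)CCCOCc1ccccc1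
A2 | alternative 2 | trans-fused 9α-hydroxy-4β,5β-dimethyl-10α-H-decalin-3,8-dione | O=C1CC[C@H]2[C@H](O)C(=O)CC[C@]2(C)[C@H]1C
A3 | alternative 3 | 9α,12-bis(tert-butyldimethylsilyloxy)-3α-(4-methoxybenzyloxy)-4β,5β-dimethyl-10α-H-eremophil-7(11)E-en-8β-ol | COc1ccc(CO[C@@H]2CC[C@H]3[C@H](O[Si](C)(C)C(C)(C)C)[C@@H](O)/C(=C(\C)CO[Si](C)(C)C(C)(C)C)C[C@]3(C)[C@H]2C)cc1
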